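**Plan**

1. Numbering: flavan O1, C2–C4, ring A = C4a–C8a, ring B (C1'–C6') on C2; side chain C1''–C3'' on C6, ring C (4-hydroxyphenyl) on C1'', ring D (4-hydroxy-2-methoxyphenyl) on C3''. Cuts, in order: the four O-benzyl groups and the 2'-O-methyl; C4–C3 together with O1–C2 (retro oxa-[4+2]); C4a–C4; C3''–ring D; C1''–ring C.
2. Enabling feature: on ring A, O1 sits on C8a ortho to C4a, C4 is a benzylic CH2 on C4a, and O7 is para to C4a, so O1=C8a–C4a=C4 is an easily formed ortho-quinone methide. C2 carries ring B, whose O2' is ortho to C1', so C3=C2 can come from a 2-vinylphenol, a vinylogous phenol with a hydrogen-bond handle.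
3. Forward: ring A enters as umbelliferone and ring C is added at C1'' by rhodium-catalysed conjugate arylation. The lactone ring (O7–C3''(=O)–C2''–C1''), absent from the target, is then opened by the ring D aryllithium, and C3'' is deoxygenated.
4. C4 is placed on C4a by ortho-formylation and reduction. The chiral-acid-catalysed cycloaddition with the ring B vinylphenol joins the two halves and closes the pyran as the last ring. O2' methylation and hydrogenolysis finish the route.
5. Stereochemistry: C1'' (R) comes from (R)-Segphos acting on the geometry-locked coumarin; C2 (S) comes from the chiral phosphoric acid in the cycloaddition.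

Key step: step 12

Assumption: precedent does not fix the sense of induction of the phosphoric acid in step 12. (R)-TRIP is written, and its commercial enantiomer takes its place if a model run (2-hydroxy-4-benzyloxybenzyl alcohol with 17) shows the opposite sense.

**Route**

Step 1
Reactants: 1 7-hydroxycoumarin (umbelliferone)
Product: 2 7-[(4-methoxybenzyl)oxy]coumarin
Conditions: PMBCl, K2CO3, DMF, 60 °C
Reagents that add atoms: 4-methoxybenzyl chloride COc1ccc(CCl)cc1
Why: Williamson etherification of the single phenol (the future O1); the 4-methoxybenzyl group is chosen because it is the only ether of the route that falls to trifluoroacetic acid in step 7.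

Step 2
Reactants: 2 7-[(4-methoxybenzyl)oxy]coumarin; 3 4-(benzyloxy)phenylboronic acid
Product: 4 (4R)-4-[4-(benzyloxy)phenyl]-7-[(4-methoxybenzyl)oxy]chroman-2-one
Conditions: 3 (5 equiv), Rh(acac)(C2H4)2 (3 mol %), (R)-Segphos (3.3 mol %), 1,4-dioxane/H2O 10:1, 60 °C
Reagents that add atoms: none
Why: Hayashi-Miyaura reaction (rhodium-catalysed asymmetric 1,4-addition of an arylboronic acid to a coumarin): the lactone ring, which is not part of the target, locks the cinnamate in the cis geometry so that the aryl-rhodium/(R)-Segphos complex meets one face only and sets C1'' as R, the sense known for 4-arylchroman-2-ones with this ligand.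

Step 3
Reactants: 4 (4R)-4-[4-(benzyloxy)phenyl]-7-[(4-methoxybenzyl)oxy]chroman-2-one
Product: 5 (4R)-4-[4-(benzyloxy)phenyl]-7-[(4-methoxybenzyl)oxy]chroman-2-ol (lactol; both C2 anomers)
Conditions: i-Bu2AlH (1.1 equiv), CH2Cl2, −78 °C; aq. potassium sodium tartrate
Reagents that add atoms: none
Why: Partial reduction of the aryl lactone with one equivalent of i-Bu2AlH at low temperature stops at the aluminium hemiacetal, as is usual for 4-arylchroman-2-ones, and leaves C1'' and both ethers untouched.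

Step 4
Reactants: 6 4-bromo-3-methoxyphenol
Product: 7 4-(benzyloxy)-1-bromo-2-methoxybenzene
Conditions: BnBr, K2CO3, acetone, reflux
Reagents that add atoms: benzyl bromide BrCc1ccccc1
Why: Williamson etherification; the aryl bromide is inert to carbonate.

Step 5
Reactants: 7 4-(benzyloxy)-1-bromo-2-methoxybenzene; 5 (4R)-4-[4-(benzyloxy)phenyl]-7-[(4-methoxybenzyl)oxy]chroman-2-ol
Product: 9 2-{(1R)-1-[4-(benzyloxy)phenyl]-3-[4-(benzyloxy)-2-methoxyphenyl]-3-hydroxypropyl}-5-[(4-methoxybenzyl)oxy]phenol (both C3 epimers), via aryllithium 8 (not isolated)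
Conditions: 7 (2.3 equiv), n-BuLi (2.2 equiv), THF, −78 °C; then 5, −78 °C to 0 °C; H2O
Reagents that add atoms: none
Why: Bromine-lithium exchange followed by 1,2-addition to the open hydroxy-aldehyde form of the lactol: the first equivalent of 8 deprotonates 5 and opens the temporary ring to the O7 phenoxide, the second forms the C3''–ring D bond, and the new carbinol centre need not be controlled because it is removed in step 7.

Step 6
Reactants: 9 2-{(1R)-1-[4-(benzyloxy)phenyl]-3-[4-(benzyloxy)-2-methoxyphenyl]-3-hydroxypropyl}-5-[(4-methoxybenzyl)oxy]phenol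
Product: 10 (3R)-3-{2-(benzyloxy)-4-[(4-methoxybenzyl)oxy]phenyl}-3-[4-(benzyloxy)phenyl]-1-[4-(benzyloxy)-2-methoxyphenyl]propan-1-ol (both C1 epimers)
Conditions: BnBr, K2CO3, DMF, rt
Reagents that add atoms: benzyl bromide BrCc1ccccc1
Why: Williamson etherification: carbonate deprotonates only the phenol O7–H and not the secondary alcohol, so O7 is kept out of the later formylation and ring closure.

Step 7
Reactants: 10 (3R)-3-{2-(benzyloxy)-4-[(4-methoxybenzyl)oxy]phenyl}-3-[4-(benzyloxy)phenyl]-1-[4-(benzyloxy)-2-methoxyphenyl]propan-1-ol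
Product: 12 3-(benzyloxy)-4-{(1R)-1-[4-(benzyloxy)phenyl]-3-[4-(benzyloxy)-2-methoxyphenyl]propyl}phenol, via PMB ether 11 (not isolated)
Conditions: Et3SiH (6 equiv), TFA/CH2Cl2 1:9, 0 °C to rt
Reagents that add atoms: none
Why: Kursanov-Parnes ionic hydrogenation and acidolysis in one flask: the 2,4-dialkoxybenzylic alcohol ionises at once and the silane reduces its cation to 11, then the same acid cleaves the 4-methoxybenzyl aryl ether and the silane scavenges its cation, while the plain benzyl aryl ethers and the non-ionisable C1'' centre persist.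

Step 8
Reactants: 12 3-(benzyloxy)-4-{(1R)-1-[4-(benzyloxy)phenyl]-3-[4-(benzyloxy)-2-methoxyphenyl]propyl}phenol
Product: 13 4-(benzyloxy)-5-{(1R)-1-[4-(benzyloxy)phenyl]-3-[4-(benzyloxy)-2-methoxyphenyl]propyl}-2-hydroxybenzaldehyde
Conditions: MgCl2, Et3N, (CH2O)n, THF, reflux; 1 M HCl
Reagents that add atoms: paraformaldehyde (formaldehyde unit) C=O
Why: Casnati-Skattebol ortho-formylation: the magnesium phenoxide delivers formaldehyde only to the ring that bears the free OH, and there to the open ortho carbon C4a (para to O7) instead of C8 between the two oxygens, so the equally electron-rich ring D stays untouched.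

Step 9
Reactants: 13 4-(benzyloxy)-5-{(1R)-1-[4-(benzyloxy)phenyl]-3-[4-(benzyloxy)-2-methoxyphenyl]propyl}-2-hydroxybenzaldehyde
Product: 14 5-(benzyloxy)-4-{(1R)-1-[4-(benzyloxy)phenyl]-3-[4-(benzyloxy)-2-methoxyphenyl]propyl}-2-(hydroxymethyl)phenol
Conditions: NaBH4, THF/MeOH, 0 °C; pH 7 buffer; used without storage
Reagents that add atoms: none
Why: Borohydride reduction of the aldehyde, kept cold and worked up at neutral pH so that the electron-rich salicyl alcohol does not ionise before step 12.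

Step 10
Reactants: 15 2,5-dihydroxybenzaldehyde
Product: 16 5-(benzyloxy)-2-hydroxybenzaldehyde
Conditions: BnBr (1.0 equiv), K2CO3 (1.0 equiv), acetone, rt to 50 °C
Reagents that add atoms: benzyl bromide BrCc1ccccc1
Why: Williamson etherification with one equivalent of base: the 2-OH is held in a hydrogen bond to the formyl group, so the 5-OH reacts.

Step 11
Reactants: 16 5-(benzyloxy)-2-hydroxybenzaldehyde
Product: 17 4-(benzyloxy)-2-vinylphenol
Conditions: Ph3PCH3Br (1.3 equiv), KOt-Bu (2.4 equiv), THF, 0 °C to rt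
Reagents that add atoms: methyltriphenylphosphonium bromide C[P+](c1ccccc1)(c1ccccc1)c1ccccc1.[Br-]
Why: Wittig methylenation, with the extra equivalent of base covering the phenol, is the standard access to 2-vinylphenols from salicylaldehydes.

Step 12
Reactants: 14 5-(benzyloxy)-4-{(1R)-1-[4-(benzyloxy)phenyl]-3-[4-(benzyloxy)-2-methoxyphenyl]propyl}-2-(hydroxymethyl)phenol; 17 4-(benzyloxy)-2-vinylphenol
Product: 19 (2S)-7-(benzyloxy)-2-[5-(benzyloxy)-2-hydroxyphenyl]-6-{(1R)-1-[4-(benzyloxy)phenyl]-3-[4-(benzyloxy)-2-methoxyphenyl]propyl}chroman, via ortho-quinone methide 18 (not isolated)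
Conditions: (R)-TRIP [(R)-3,3'-bis(2,4,6-triisopropylphenyl)-1,1'-binaphthyl-2,2'-diyl hydrogen phosphate] (10 mol %), 17 (3 equiv), 5 Å MS, toluene, −20 °C to 0 °C, 14 added slowly by syringe pump; Et3N quench
Reagents that add atoms: none
Why: Proposed new method: the chiral phosphoric acid ionises the doubly donor-activated benzylic alcohol of 14 (O1–H ortho and O7-benzyl para to C4a) to ortho-quinone methide 18, holds its C8a=O through the acidic P–OH and the O2'–H of vinylphenol 17 through the P=O, and the vinylogous-phenol terminus C3 attacks the methide carbon C4 while O1 closes on C2. The closest known reaction type is the chiral-phosphoric-acid-catalysed inverse-electron-demand oxa-Diels-Alder reaction of aryl-substituted ortho-quinone methides, formed in situ from ortho-hydroxybenzyl alcohols, with ortho-hydroxystyrenes or vinylindoles; new here is a methide terminus without substituent, so that C2 is the only centre formed. The pyran ring closes in a concerted but strongly asynchronous [4+2] mode (four-atom unit O1=C8a–C4a=C4, two-atom unit C3=C2), with C4–C3 bonding running ahead of O1–C2 bonding. C2 is set as S by the catalyst alone, because the doubly hydrogen-bonded assembly exposes one face of the styrene to O1, while C1'' lies on the far edge of ring A and should neither help nor hinder. Regiochemistry (2-aryl, not 3-aryl) follows from polarity, closure can use only O1 because O7 is benzylated, and Friedel-Crafts attack by the dialkoxyarene rings or dimerisation of 18 is held back by slow addition of 14 to an excess of the hydrogen-bond-activated 17. Low temperature and the amine quench guard the acid-labile C2–O1 bond against re-ionisation.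

Step 13
Reactants: 19 (2S)-7-(benzyloxy)-2-[5-(benzyloxy)-2-hydroxyphenyl]-6-{(1R)-1-[4-(benzyloxy)phenyl]-3-[4-(benzyloxy)-2-methoxyphenyl]propyl}chroman
Product: 20 (2S)-7-(benzyloxy)-2-[5-(benzyloxy)-2-methoxyphenyl]-6-{(1R)-1-[4-(benzyloxy)phenyl]-3-[4-(benzyloxy)-2-methoxyphenyl]propyl}chroman
Conditions: MeI, K2CO3, DMF, 0 °C to rt
Reagents that add atoms: iodomethane CI
Why: Williamson etherification of the only free phenol turns the O2'–H handle of step 12 into the 2'-methoxy group of the target, and mild base at or below room temperature should keep the phenoxide from expelling O1 (retro-oxa-Michael), so C2 is retained.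

Step 14
Reactants: 20 (2S)-7-(benzyloxy)-2-[5-(benzyloxy)-2-methoxyphenyl]-6-{(1R)-1-[4-(benzyloxy)phenyl]-3-[4-(benzyloxy)-2-methoxyphenyl]propyl}chroman
Product: 21 (2S)-2-(5-hydroxy-2-methoxyphenyl)-6-[(1R)-3-(4-hydroxy-2-methoxyphenyl)-1-(4-hydroxyphenyl)propyl]chroman-7-ol (target)
Conditions: H2 (1 atm), 10 % Pd/C, EtOAc/MeOH, rt, stopped after uptake of four equivalents
Reagents that add atoms: none
Why: Catalytic hydrogenolysis of the four aryl benzyl ethers in neutral medium, as practised on perbenzylated flavans; the cyclic secondary C2–O1 ether reacts much more slowly and neither stereocentre is touched.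

**Compound list**

1 | 7-hydroxycoumarin (umbelliferone) | O=c1ccc2ccc(O)cc2o1 | starting material
2 | 7-[(4-methoxybenzyl)oxy]coumarin | O=c1ccc2ccc(OCc3ccc(OC)cc3)cc2o1 | intermediate
3 | 4-(benzyloxy)phenylboronic acid | OB(O)c1ccc(OCc2ccccc2)cc1 | starting material
4 | (4R)-4-[4-(benzyloxy)phenyl]-7-[(4-methoxybenzyl)oxy]chroman-2-one | O=C1C[C@H](c2ccc(OCc3ccccc3)cc2)c2ccc(OCc3ccc(OC)cc3)cc2O1 | intermediate
5 | (4R)-4-[4-(benzyloxy)phenyl]-7-[(4-methoxybenzyl)oxy]chroman-2-ol (both C2 anomers) | OC1C[C@H](c2ccc(OCc3ccccc3)cc2)c2ccc(OCc3ccc(OC)cc3)cc2O1 | intermediate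
6 | 4-bromo-3-methoxyphenol | COc1cc(O)ccc1Br | starting material
7 | 4-(benzyloxy)-1-bromo-2-methoxybenzene | COc1cc(OCc2ccccc2)ccc1Br | intermediate
8 | [4-(benzyloxy)-2-methoxyphenyl]lithium | COc1cc(OCc2ccccc2)ccc1[Li] | intermediate
9 | 2-{(1R)-1-[4-(benzyloxy)phenyl]-3-[4-(benzyloxy)-2-methoxyphenyl]-3-hydroxypropyl}-5-[(4-methoxybenzyl)oxy]phenol (both C3 epimers) | COc1cc(OCc2ccccc2)ccc1C(O)C[C@H](c1ccc(OCc2ccccc2)cc1)c1ccc(OCc2ccc(OC)cc2)cc1O | intermediate
10 | (3R)-3-{2-(benzyloxy)-4-[(4-methoxybenzyl)oxy]phenyl}-3-[4-(benzyloxy)phenyl]-1-[4-(benzyloxy)-2-methoxyphenyl]propan-1-ol (both C1 epimers) | COc1cc(OCc2ccccc2)ccc1C(O)C[C@H](c1ccc(OCc2ccccc2)cc1)c1ccc(OCc2ccc(OC)cc2)cc1OCc1ccccc1 | intermediate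
11 | 2-(benzyloxy)-1-{(1R)-1-[4-(benzyloxy)phenyl]-3-[4-(benzyloxy)-2-methoxyphenyl]propyl}-4-[(4-methoxybenzyl)oxy]benzene | COc1cc(OCc2ccccc2)ccc1CC[C@H](c1ccc(OCc2ccccc2)cc1)c1ccc(OCc2ccc(OC)cc2)cc1OCc1ccccc1 | intermediate
12 | 3-(benzyloxy)-4-{(1R)-1-[4-(benzyloxy)phenyl]-3-[4-(benzyloxy)-2-methoxyphenyl]propyl}phenol | COc1cc(OCc2ccccc2)ccc1CC[C@H](c1ccc(OCc2ccccc2)cc1)c1ccc(O)cc1OCc1ccccc1 | intermediate
13 | 4-(benzyloxy)-5-{(1R)-1-[4-(benzyloxy)phenyl]-3-[4-(benzyloxy)-2-methoxyphenyl]propyl}-2-hydroxybenzaldehyde | COc1cc(OCc2ccccc2)ccc1CC[C@H](c1ccc(OCc2ccccc2)cc1)c1cc(C=O)c(O)cc1OCc1ccccc1 | intermediate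
14 | 5-(benzyloxy)-4-{(1R)-1-[4-(benzyloxy)phenyl]-3-[4-(benzyloxy)-2-methoxyphenyl]propyl}-2-(hydroxymethyl)phenol | COc1cc(OCc2ccccc2)ccc1CC[C@H](c1ccc(OCc2ccccc2)cc1)c1cc(CO)c(O)cc1OCc1ccccc1 | intermediate
15 | 2,5-dihydroxybenzaldehyde | O=Cc1cc(O)ccc1O | starting material
16 | 5-(benzyloxy)-2-hydroxybenzaldehyde | O=Cc1cc(OCc2ccccc2)ccc1O | intermediate
17 | 4-(benzyloxy)-2-vinylphenol | C=Cc1cc(OCc2ccccc2)ccc1O | intermediate
18 | 3-(benzyloxy)-4-{(1R)-1-[4-(benzyloxy)phenyl]-3-[4-(benzyloxy)-2-methoxyphenyl]propyl}-6-methylidenecyclohexa-2,4-dien-1-one | COc1cc(OCc2ccccc2)ccc1CC[C@H](c1ccc(OCc2ccccc2)cc1)C1=CC(=C)C(=O)C=C1OCc1ccccc1 | intermediate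
19 | (2S)-7-(benzyloxy)-2-[5-(benzyloxy)-2-hydroxyphenyl]-6-{(1R)-1-[4-(benzyloxy)phenyl]-3-[4-(benzyloxy)-2-methoxyphenyl]propyl}chroman | COc1cc(OCc2ccccc2)ccc1CC[C@H](c1ccc(OCc2ccccc2)cc1)c1cc2c(cc1OCc1ccccc1)O[C@H](c1cc(OCc3ccccc3)ccc1O)CC2 | intermediate
20 | (2S)-7-(benzyloxy)-2-[5-(benzyloxy)-2-methoxyphenyl]-6-{(1R)-1-[4-(benzyloxy)phenyl]-3-[4-(benzyloxy)-2-methoxyphenyl]propyl}chroman | COc1cc(OCc2ccccc2)ccc1CC[C@H](c1ccc(OCc2ccccc2)cc1)c1cc2c(cc1OCc1ccccc1)O[C@H](c1cc(OCc3ccccc3)ccc1OC)CC2 | intermediate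
21 | (2S)-2-(5-hydroxy-2-methoxyphenyl)-6-[(1R)-3-(4-hydroxy-2-methoxyphenyl)-1-(4-hydroxyphenyl)propyl]chroman-7-ol | COc1cc(O)ccc1CC[C@H](c1ccc(O)cc1)c1cc2c(cc1O)O[C@H](c1cc(O)ccc1OC)CC2 | target

**Step count**

Total step count: 14.
Longest linear sequence: 11 steps from 1 (steps 1, 2, 3, 5, 6, 7, 8, 9, 12, 13, 14).

**Steps most likely to fail**

First, step 12 (labelled step).
- What may go wrong:
  - sluggish ionisation of the primary benzylic alcohol;
  - oligomerisation of the quinone methide;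
  - poor facial selectivity at C2;
  - acid-induced re-opening of the C2–O1 bond with loss of configuration.
- The fallback uses known chemistry only. It sets out from 13 and comes back at 20.
- Commercial 2',5'-dihydroxyacetophenone is benzylated at the non-chelated 5'-OH (BnBr, K2CO3) to 5-benzyloxy-2-hydroxyacetophenone F1. This is methylated (MeI, K2CO3) to 5-benzyloxy-2-methoxyacetophenone F2.
- Claisen-Schmidt condensation of F2 with 13 (KOH, EtOH) should give the 2-hydroxy-retrochalcone F3.
- Hydrogenation over RhCl(PPh3)3 saturates only the C=C bond and should give the dihydro-retrochalcone F4.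
- Noyori asymmetric transfer hydrogenation with RuCl(p-cymene)[(R,R)-TsDPEN] in HCO2H/Et3N should give the (R)-carbinol F5.
- Intramolecular Mitsunobu etherification (PPh3, DIAD, THF, 0 °C) closes O1–C2 with inversion and gives 20.

Second, step 7.
- What may go wrong:
  - capture of the 4-methoxybenzyl cation by the electron-rich rings A and D instead of by the silane;
  - partial loss of benzyl ethers;
  - acid-induced departure of the C1'' substituent from ring A.
- The fallback avoids carbocations altogether. It sets out from 4 (and uses 7) and comes back at 12 by way of 11, which is now isolated.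
- LiAlH4 reduces the lactone to the phenol-alcohol F6. BnBr/K2CO3 then gives the O7-benzyl primary alcohol F7, and Appel iodination (I2, PPh3, imidazole) gives the primary iodide F8.
- Zinc insertion (Zn dust, LiCl, THF) gives the alkylzinc iodide F9. Negishi coupling of F9 with 7 (Pd(OAc)2, SPhos) forms the C3''–ring D bond and gives 11.
- DDQ in CH2Cl2/pH 7 buffer then removes the 4-methoxybenzyl group oxidatively to give 12.
- DDQ may also attack the C1''–H bond, which is why this sequence is only the reserve.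

Third, step 9.
- What may go wrong: premature ionisation of the product on work-up or on silica with self-condensation, or over-reduction through the quinone methide to the cresol.
- The fallback sets out from 12 and comes back at 14, bypassing 13.
- Boronate-templated ortho-hydroxymethylation is run with PhB(OH)2, (CH2O)n and catalytic propionic acid in toluene, with removal of water. It should give the 2-phenyl-4H-1,3,2-benzodioxaborin F10, a storable mask of the salicyl alcohol.
- Exchange with propane-1,3-diol in THF at room temperature, immediately before step 12, releases 14.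

**Further compounds**

F1 | step 12 | 5-benzyloxy-2-hydroxyacetophenone: 1-[5-(benzyloxy)-2-hydroxyphenyl]ethanone | CC(=O)c1cc(OCc2ccccc2)ccc1O
F2 | step 12 | 5-benzyloxy-2-methoxyacetophenone: 1-[5-(benzyloxy)-2-methoxyphenyl]ethanone | CC(=O)c1cc(OCc2ccccc2)ccc1OC
F3 | step 12 | 2-hydroxy-retrochalcone: (2E)-3-[4-(benzyloxy)-5-{(1R)-1-[4-(benzyloxy)phenyl]-3-[4-(benzyloxy)-2-methoxyphenyl]propyl}-2-hydroxyphenyl]-1-[5-(benzyloxy)-2-methoxyphenyl]prop-2-en-1-one | COc1cc(OCc2ccccc2)ccc1CC[C@H](c1ccc(OCc2ccccc2)cc1)c1cc(/C=C/C(=O)c2cc(OCc3ccccc3)ccc2OC)c(O)cc1OCc1ccccc1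
F4 | step 12 | dihydro-retrochalcone: 3-[4-(benzyloxy)-5-{(1R)-1-[4-(benzyloxy)phenyl]-3-[4-(benzyloxy)-2-methoxyphenyl]propyl}-2-hydroxyphenyl]-1-[5-(benzyloxy)-2-methoxyphenyl]propan-1-one | COc1cc(OCc2ccccc2)ccc1CC[C@H](c1ccc(OCc2ccccc2)cc1)c1cc(CCC(=O)c2cc(OCc3ccccc3)ccc2OC)c(O)cc1OCc1ccccc1
F5 | step 12 | (R)-carbinol: 5-(benzyloxy)-2-{(3R)-3-[5-(benzyloxy)-2-methoxyphenyl]-3-hydroxypropyl}-4-{(1R)-1-[4-(benzyloxy)phenyl]-3-[4-(benzyloxy)-2-methoxyphenyl]propyl}phenol | COc1cc(OCc2ccccc2)ccc1CC[C@H](c1ccc(OCc2ccccc2)cc1)c1cc(CC[C@@H](O)c2cc(OCc3ccccc3)ccc2OC)c(O)cc1OCc1ccccc1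
F6 | step 7 | phenol-alcohol: 2-{(1R)-1-[4-(benzyloxy)phenyl]-3-hydroxypropyl}-5-[(4-methoxybenzyl)oxy]phenol | OCC[C@H](c1ccc(OCc2ccccc2)cc1)c1ccc(OCc2ccc(OC)cc2)cc1O
F7 | step 7 | O7-benzyl primary alcohol: (3R)-3-{2-(benzyloxy)-4-[(4-methoxybenzyl)oxy]phenyl}-3-[4-(benzyloxy)phenyl]propan-1-ol | OCC[C@H](c1ccc(OCc2ccccc2)cc1)c1ccc(OCc2ccc(OC)cc2)cc1OCc1ccccc1
F8 | step 7 | primary iodide: 2-(benzyloxy)-1-{(1R)-1-[4-(benzyloxy)phenyl]-3-iodopropyl}-4-[(4-methoxybenzyl)oxy]benzene | ICC[C@H](c1ccc(OCc2ccccc2)cc1)c1ccc(OCc2ccc(OC)cc2)cc1OCc1ccccc1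
F9 | step 7 | alkylzinc iodide: [(3R)-3-{2-(benzyloxy)-4-[(4-methoxybenzyl)oxy]phenyl}-3-[4-(benzyloxy)phenyl]propyl]zinc iodide | I[Zn]CC[C@H](c1ccc(OCc2ccccc2)cc1)c1ccc(OCc2ccc(OC)cc2)cc1OCc1ccccc1
F10 | step 9 | 2-phenyl-4H-1,3,2-benzodioxaborin: 7-(benzyloxy)-6-{(1R)-1-[4-(benzyloxy)phenyl]-3-[4-(benzyloxy)-2-methoxyphenyl]propyl}-2-phenyl-4H-1,3,2-benzodioxaborinine | COc1cc(OCc2ccccc2)ccc1CC[C@H](c1ccc(OCc2ccccc2)cc1)c1cc2COB(c3ccccc3)Oc2cc1OCc1ccccc1
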